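The data come from a simulation on assumed constants; the scatter is artificial.

Rank these flasks by the ring they hold at 25 h and again at 80 min, and say how much the first and the last hold.

| flask | starting material | protic impurity | remark | time |
|---|---|---|---|---|
| Wednesday's | 0.23 M | 0.294 M | run made earlier |  |
| Monday's | 0.51 M | 0.294 M | run made earlier |  |
| Tuesday's | 0.90 M | 0.294 M | run made earlier |  |
| Thursday's | 0.98 M | 0.36 M | run made earlier |  |
| south-east | 0.30 M | 0.100 M |  | 25 h |
| north-east | 0.30 M | 0.800 M |  | 25 h |
| south-west | 0.60 M | 0.600 M |  | 25 h |
| west | 0.98 M | 0.294 M |  | 25 h |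

| run | time / h | ring / % | starting material / % |
|---|---|---|---|
| Wednesday's | 1.33 | 60.7 | 28.2 |
| Wednesday's | 2.50 | 77.2 | 10.2 |
| Wednesday's | 5.00 | 84.7 | 1.7 |
| Wednesday's | 10.0 | 86.0 | 0 |
| Wednesday's | 20.0 | 86.1 | 0 |
| Monday's | 1.33 | 56.4 | 25.8 |
| Monday's | 2.50 | 70.5 | 7.9 |
| Monday's | 5.00 | 78.5 | 0.7 |
| Monday's | 10.0 | 79.3 | 0.2 |
| Monday's | 20.0 | 79.8 | 0.4 |
| Tuesday's | 1.50 | 55.6 | 17.7 |
| Tuesday's | 4.00 | 69.8 | 1.0 |
| Tuesday's | 8.00 | 71.4 | 0 |
| Tuesday's | 12.0 | 72.1 | 0.2 |
| Tuesday's | 20.0 | 71.4 | 0.6 |
| Thursday's | 1.33 | 52.0 | 21.8 |
| Thursday's | 2.50 | 63.4 | 7.4 |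
| Thursday's | 5.00 | 68.9 | 1.1 |
| Thursday's | 10.0 | 69.6 | 0.3 |
| Thursday's | 20.0 | 70.2 | 0 |

(readings scatter by 0.5 percentage points)

* the flasks by amount of ring, in percent of the starting material charged, highest first, at 25 h (south-east / north-east / south-west / west)
* the same order at 80 min (south-east / north-east / south-west / west)
* the amount of ring, in percent of the starting material charged of the flask you put first, at 25 h
* the amount of ring, in percent of the starting material charged of the flask you put last, at 25 h



Start with two readings that seem to quarrel. Wednesday's run holds more protic impurity than starting material, 0.294 M against 0.23 M. Tuesday's holds about a third as much impurity as starting material, yet its ring stops lower, at 71.4% against 86.1%. A fixed charge used up mole for mole costs a smaller share of a larger batch, so the impurity isn't simply being titrated.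

Write the impurity's balance: taken mole for mole, it can have taken no more than the starting material that missed the ring. On Wednesday that reads 0.0320 M, which is 10.9% of the impurity. So on Wednesday [protic impurity] stays near its charge, and the impurity acts as a pseudo-first-order competitor, not a limiting reagent.

Compare rates, then. Wednesday's ring gives 0.161, the loss ratio: everything that isn't ring, per ring made. Tuesday's gives 0.401 at the same impurity, so read a slope of 0.357 M⁻¹ on [starting material]. What remains of Wednesday's ratio, divided by its impurity, reads 0.270 M⁻¹ on [protic impurity]. Test this on Thursday's run, which was not used: it gives 69.1% against the reading 70.2%.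

My reckoning gives south-east 88.2%, north-east 75.6%, south-west 72.7% and west 70.0%. Expect the same order at 80 min: the readings at 1.33 h on Wednesday and Thursday, 60.7% and 52.0%, already stand in the order of those two runs' plateaus.

The forecast gives south-east > north-east > south-west > west at 25 h and south-east > north-east > south-west > west at 80 min, with 88% (85% to 90.5%) for the first flask and 70.4% (69% to 71.8%) for the last. Its north-east stands at 76, and it cautions: “The impurity effect is weakly determined”.

The flasks give south-east > north-east > south-west > west at 25 h and south-east > north-east > south-west > west at 80 min, with 88.2% in the first and 70.5% in the last.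

    starting material + protic impurity → quenched substrate (k = 0.240 M⁻¹ h⁻¹)
    2 starting material → open dimer (k = 0.280 M⁻¹ h⁻¹)
    starting material → ring (k = 0.800 h⁻¹)
    starting material + open dimer → open trimer (k = 0.260 M⁻¹ h⁻¹)

Take west with 2.5 M of starting material, so its unchanged impurity charge comes to 0.118 equiv. Wednesday's loss ratio plus the slope over the added charge gives 0.972, hence 50.7% ring. That flask holds 52.2% ring at 25 h. In that flask the starting material stands at 0%, although the impurity is the much smaller charge, and 68% of that impurity remains unbound.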